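**Plan**

1. Numbering: tetralin C1 bears ring C and joins C8a of ring A; C2 and C3 carry the arms C2a and C3a; C4 is the CH2 on C4a.
2. Enabling feature: C1 holds two electron-rich aryl groups (ring C, and ring A through C8a) and lies 1,3 to C3a, so it can be an acetal carbon linked through oxygen to C3a.
3. Cuts: the C3a O–CH3 bond; then C1–C8a and C1–ring C in one operation (to an oxolane methyl acetal and veratrole); then the C2a O–CH3 bond, C1–C2 (to a β-benzyl lactone) and C3–C4 (Stobbe).
4. Forward: ring A is joined to the chain C4–C3(C3a)–C2–C2a and the lactone forms. C1 is added as CH(OMe)2, and reduction with acetal exchange switches the ring to the oxolane (O between C1 and C3a). The key step attaches ring C, opens the oxolane and closes ring B.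
5. Arms that are trans on ring B are cis on the oxolane, because at C3 the ring member and the substituent (C4 and C3a) change places. Hence C1, not C2a, is the group introduced trans on the lactone.
6. Stereochemistry: C3 comes from asymmetric hydrogenation, C2 from attack anti to the C3 benzyl group on the lactone, and C1 from the all-equatorial chair-like closure of ring B.

Key step: step 7

Assumption: (R,R)-Et-DuPHOS, which gives (R)-amino acid derivatives from enamides, is taken to give the spatially analogous (S)-2-substituted succinate. The sign of rotation of the benzyl lactone would check this, and the ligand antipode is equally available.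

**Step 1**
Reactants: 1 veratraldehyde; 2 dimethyl succinate
Product: 3 (E)-4-(3,4-dimethoxyphenyl)-3-(methoxycarbonyl)but-3-enoic acid
Conditions: NaOMe, MeOH, reflux; then aq. HCl
Reagents that add atoms: none
Why: The Stobbe condensation of an aromatic aldehyde with a succinic diester is driven by irreversible formation of the carboxylate and should give mainly the E half-ester (aryl trans to the ester), with the free acid on the future C2a and the ester on the future C3a.

**Step 2**
Reactants: 3 (E)-4-(3,4-dimethoxyphenyl)-3-(methoxycarbonyl)but-3-enoic acid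
Product: 4 (S)-4-(3,4-dimethoxyphenyl)-3-(methoxycarbonyl)butanoic acid
Conditions: H2 (5 bar), [Rh(cod)((R,R)-Et-DuPHOS)]BF4 (0.2 mol %), NaOMe (10 mol %), MeOH, rt
Reagents that add atoms: none
Why: Rhodium-catalysed asymmetric hydrogenation of Stobbe-derived itaconate half-esters is established for this ligand class, the carboxylate arm chelating the metal as the amide of an enamide does, so that the twofold-symmetric phospholane fixes the alkene face and sets C3 as S.

**Step 3**
Reactants: 4 (S)-4-(3,4-dimethoxyphenyl)-3-(methoxycarbonyl)butanoic acid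
Product: 6 (S)-4-(3,4-dimethoxybenzyl)oxolan-2-one, via hydroxy acid 5 (not isolated)
Conditions: KOH (1 equiv), EtOH; CaCl2, NaBH4, EtOH, −10 °C → rt; then 3 M HCl, rt
Reagents that add atoms: none
Why: Ca(BH4)2 made in the flask reduces the methyl ester but not the carboxylate salt (chemoselective borohydride reduction), and acidification lactonises 5 in a 5-exo-trig closure without touching C3.

**Step 4**
Reactants: 6 (S)-4-(3,4-dimethoxybenzyl)oxolan-2-one
Product: 8 (3R,4S)-4-(3,4-dimethoxybenzyl)-3-(dimethoxymethyl)oxolan-2-one (3,4-trans), via silyl ketene acetal 7 (not isolated)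
Conditions: LiN(i-Pr)2, THF, −78 °C; Me3SiCl; solvent change to CH2Cl2; HC(OMe)3 (3 equiv), Me3SiOTf (10 mol %), −78 °C
Reagents that add atoms: trimethyl orthoformate COC(OC)OC; chlorotrimethylsilane C[Si](C)(C)Cl (its atoms stay only in 7)
Why: Mukaiyama-type alkylation of a ketene silyl acetal by the dimethoxycarbenium ion released from an orthoformate is known for ester and lactone donors, and the electrophile should reach C2 anti to the C3 benzyl group to give the trans (also thermodynamic) lactone, with C1 already at the aldehyde oxidation level.

**Step 5**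
Reactants: 8 (3R,4S)-4-(3,4-dimethoxybenzyl)-3-(dimethoxymethyl)oxolan-2-one
Product: 10 [(3S,4S)-4-(3,4-dimethoxybenzyl)-2-methoxyoxolan-3-yl]methanol (3,4-cis; anomer mixture), via diol acetal 9 (not isolated)
Conditions: LiAlH4, THF, 0 °C; H2O/NaOH work-up; then pyridinium p-toluenesulfonate (10 mol %), CH2Cl2, rt
Reagents that add atoms: none
Why: Hydride reduction of the lactone to the 1,4-diol spares the acetal, and mild acid then drives an intramolecular transacetalisation in which only the C3a hydroxyl can reach C1 through a five-membered ring (the C2a hydroxyl would need a four-membered one), so the two primary alcohols are told apart while C2 and C3 stay untouched and their arms become cis on the new ring.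

**Step 6**
Reactants: 10 [(3S,4S)-4-(3,4-dimethoxybenzyl)-2-methoxyoxolan-3-yl]methanol
Product: 11 (3S,4S)-4-(3,4-dimethoxybenzyl)-2-methoxy-3-(methoxymethyl)oxolane (the O-methyl lactol; 3,4-cis; anomer mixture)
Conditions: NaH, MeI, THF, 0 °C → rt
Reagents that add atoms: iodomethane CI
Why: Williamson ether synthesis on the only free hydroxyl group caps the C2 arm, and because C1 is locked as a base-stable acetal there is no acidic C–H at C2 and no epimerisation is possible.

**Step 7**
Reactants: 11 (3S,4S)-4-(3,4-dimethoxybenzyl)-2-methoxy-3-(methoxymethyl)oxolane; 12 veratrole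
Product: 15 [(2S,3S,4R)-4-(3,4-dimethoxyphenyl)-6,7-dimethoxy-3-(methoxymethyl)-1,2,3,4-tetrahydronaphthalen-2-yl]methanol, via aryloxolane 13 (not isolated), via bridged ether 14 (not isolated)
Conditions: 12 (5 equiv), BF3·OEt2 (2.5 equiv), CH2Cl2, −40 °C → rt; aq. NaHCO3
Reagents that add atoms: none
Why: Proposed new method: BF3 ionises the C1–OMe bond of 11 to a five-membered oxocarbenium ion, veratrole attacks it para to a methoxy group from the face opposite both arms (C1–ring C bond, 13), and the acid then opens the now doubly activated benzylic C1–O bond to a C1 cation that ring A captures para to its C6 methoxy group (C1–C8a bond), the ring oxygen ending as the C3a hydroxyl. The closest known reaction types are the Lewis-acid Friedel–Crafts C-arylation of cyclic methyl acetals and lactols by electron-rich arenes and the acid rearrangement of 2-aryl-4-benzyloxolane lignans to aryltetralins, and only their merger at one carbon in one flask is untested. Ring B closes as a six-membered ring by intramolecular Friedel–Crafts alkylation, formally 6-exo-tet because the breaking C1–O bond lies outside the new ring, through a chair-like array. C1, the only new stereocentre, is controlled by C2 and C3: ring C and both arms are equatorial only in the array that gives the 1,2-trans (1R) isomer, and since C1 is planar at that stage the C1 configuration of 13 is irrelevant. If ring A adds first, which must occur on the oxolane face that also carries the C2 arm (6-exo-trig), bridged ether 14 reionises to a C1 cation stabilised by the C6 methoxy group and veratrole adds anti to the C2 arm, so both orders should converge on 15. The step needs mixed rather than double veratrole arylation, para regiochemistry and retention at C2; the tether makes ring A faster than a second veratrole, the other ortho site of ring A is flanked by chain and methoxy group, and the O-methyl lactol cannot open to an enolisable aldehyde while low temperature disfavours proton loss from C2.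

**Step 8**
Reactants: 15 [(2S,3S,4R)-4-(3,4-dimethoxyphenyl)-6,7-dimethoxy-3-(methoxymethyl)-1,2,3,4-tetrahydronaphthalen-2-yl]methanol
Product: 16 phyltetralin, (1R,2S,3S)-1-(3,4-dimethoxyphenyl)-6,7-dimethoxy-2,3-bis(methoxymethyl)-1,2,3,4-tetrahydronaphthalene
Conditions: NaH, MeI, THF, 0 °C → rt
Reagents that add atoms: iodomethane CI
Why: Williamson ether synthesis on the primary C3a hydroxyl freed in step 7 completes the second methoxymethyl arm, and none of the three stereocentres carries a hydrogen acidic enough to be removed under these conditions.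

**Compound list**

1 | veratraldehyde (3,4-dimethoxybenzaldehyde) | O=Cc1ccc(OC)c(OC)c1 | starting material
2 | dimethyl succinate | COC(=O)CCC(=O)OC | starting material
3 | (E)-4-(3,4-dimethoxyphenyl)-3-(methoxycarbonyl)but-3-enoic acid | COC(=O)/C(CC(=O)O)=C/c1ccc(OC)c(OC)c1 | intermediate
4 | (S)-4-(3,4-dimethoxyphenyl)-3-(methoxycarbonyl)butanoic acid | COC(=O)[C@@H](Cc1ccc(OC)c(OC)c1)CC(=O)O | intermediate
5 | (S)-3-(3,4-dimethoxybenzyl)-4-hydroxybutanoic acid (not isolated) | OC[C@@H](Cc1ccc(OC)c(OC)c1)CC(=O)O | intermediate
6 | (S)-4-(3,4-dimethoxybenzyl)oxolan-2-one | O=C1OC[C@@H](Cc2ccc(OC)c(OC)c2)C1 | intermediate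
7 | (S)-{[4-(3,4-dimethoxybenzyl)-4,5-dihydrofuran-2-yl]oxy}trimethylsilane (not isolated) | C[Si](C)(C)OC1=C[C@H](Cc2ccc(OC)c(OC)c2)CO1 | intermediate
8 | (3R,4S)-4-(3,4-dimethoxybenzyl)-3-(dimethoxymethyl)oxolan-2-one, 3,4-trans | O=C1OC[C@@H](Cc2ccc(OC)c(OC)c2)[C@@H]1C(OC)OC | intermediate
9 | (2S,3S)-2-(3,4-dimethoxybenzyl)-3-(dimethoxymethyl)butane-1,4-diol (not isolated) | OC[C@@H](C(OC)OC)[C@@H](CO)Cc1ccc(OC)c(OC)c1 | intermediate
10 | [(3S,4S)-4-(3,4-dimethoxybenzyl)-2-methoxyoxolan-3-yl]methanol, 3,4-cis, anomer mixture | COC1OC[C@@H](Cc2ccc(OC)c(OC)c2)[C@H]1CO | intermediate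
11 | (3S,4S)-4-(3,4-dimethoxybenzyl)-2-methoxy-3-(methoxymethyl)oxolane, 3,4-cis, anomer mixture | COC1OC[C@@H](Cc2ccc(OC)c(OC)c2)[C@H]1COC | intermediate
12 | veratrole (1,2-dimethoxybenzene) | COc1ccccc1OC | starting material
13 | (2R,3S,4S)-4-(3,4-dimethoxybenzyl)-2-(3,4-dimethoxyphenyl)-3-(methoxymethyl)oxolane, 2,3-trans-3,4-cis (not isolated) | COc1ccc(cc1OC)[C@@H]1OC[C@@H](Cc2ccc(OC)c(OC)c2)[C@H]1COC | intermediate
14 | (1S,2S,3S)-6,7-dimethoxy-2-(methoxymethyl)-1,3-(epoxymethano)tetralin, O on C1 bridged to C3a (alternative order, not isolated) | COC[C@@H]1[C@H]2CO[C@@H]1c3cc(OC)c(OC)cc3C2 | intermediate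
15 | [(2S,3S,4R)-4-(3,4-dimethoxyphenyl)-6,7-dimethoxy-3-(methoxymethyl)-1,2,3,4-tetrahydronaphthalen-2-yl]methanol (1R,2S,3S in the numbering of the plan) | OC[C@H]1Cc2cc(OC)c(OC)cc2[C@@H](c2ccc(OC)c(OC)c2)[C@@H]1COC | intermediate
16 | phyltetralin, (1R,2S,3S) | COC[C@H]1Cc2cc(OC)c(OC)cc2[C@@H](c2ccc(OC)c(OC)c2)[C@@H]1COC | target

Total steps: 8. Longest linear sequence: 8 (1 → 16); veratrole 12 enters as purchased.

**Steps most likely to fail**

**Step 7.**
- Proton loss from C2 of the oxocarbenium ion would scramble C2 and open the way to loss of methanol from the C2 arm.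
- Intermolecular capture by the only moderately nucleophilic veratrole may be slow.
- Facial selectivity at C1 may erode if veratrole adds last.

The fallback uses known chemistry and brings ring C in as an organometallic. It sets out from 11. Hydrolysis with dilute HCl in THF would give the lactol (3S,4S)-4-(3,4-dimethoxybenzyl)-3-(methoxymethyl)oxolan-2-ol F1. Addition of commercial 3,4-(MeO)2C6H3MgBr to its open form would give the diol (2S,3S)-2-(3,4-dimethoxybenzyl)-3-[(3,4-dimethoxyphenyl)(hydroxy)methyl]-4-methoxybutan-1-ol F2. CF3CO2H in CH2Cl2 then ionises the benzylic alcohol and closes ring B by the established cyclisation of such diols. The route is rejoined at 15.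

**Step 4.**
- C-silylation or hydrolysis of the ketene acetal may compete.
- Acid-induced loss of methanol from the new acetal would erase C2.

The fallback sets out from 6. Claisen formylation with methyl formate and NaH in THF would give (S)-4-(3,4-dimethoxybenzyl)-3-(hydroxymethylidene)oxolan-2-one F3. Acetalisation with HC(OMe)3 in MeOH under catalytic H2SO4 equilibrates C2 toward the more stable trans isomer. The route is rejoined at 8.

**Step 2.**
- Enantioface discrimination may be insufficient on this aryl-substituted alkene.
- The sense of induction may be opposite to the one assumed.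

The fallback sets out from 3. Hydrogenation over Pd/C in MeOH would give the racemic half-ester 4-(3,4-dimethoxyphenyl)-3-(methoxycarbonyl)butanoic acid F4. Its salts with (R)-1-phenylethylamine are separated by crystallisation. The (R)-1-phenylethylammonium salt of the (S)-acid F5 is taken from crystals or mother liquor as the rotation dictates. Acidification rejoins the route at 4.

**Further compounds**

F1 | step 7 | (3S,4S)-4-(3,4-dimethoxybenzyl)-3-(methoxymethyl)oxolan-2-ol, 3,4-cis, anomer mixture | OC1OC[C@@H](Cc2ccc(OC)c(OC)c2)[C@H]1COC
F2 | step 7 | (2S,3S)-2-(3,4-dimethoxybenzyl)-3-[(3,4-dimethoxyphenyl)(hydroxy)methyl]-4-methoxybutan-1-ol, carbinol epimers | OC(c1ccc(OC)c(OC)c1)[C@H](COC)[C@@H](CO)Cc1ccc(OC)c(OC)c1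
F3 | step 4 | (S)-4-(3,4-dimethoxybenzyl)-3-(hydroxymethylidene)oxolan-2-one | O=C1OC[C@@H](Cc2ccc(OC)c(OC)c2)C1=CO
F4 | step 2 | racemic 4-(3,4-dimethoxyphenyl)-3-(methoxycarbonyl)butanoic acid | COC(=O)C(Cc1ccc(OC)c(OC)c1)CC(=O)O
F5 | step 2 | (R)-1-phenylethylammonium (S)-4-(3,4-dimethoxyphenyl)-3-(methoxycarbonyl)butanoate | COC(=O)[C@@H](Cc1ccc(OC)c(OC)c1)CC(=O)[O-].C[C@@H]([NH3+])c1ccccc1
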